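**Plan**
Numbering (target): bicyclo[3.3.1]nonane C1 (benzoyl) to C9 (bridge C=O), ketones C2 and C4, geranyl on C5, CMe2 at C8, bridge C7–C10–C11–C3, cyclopentane C3–C11–C12(Me2)–C13–C14.
Retrosynthetic cuts, in order: C1–COPh; C5–C6 and C5–geranyl; C1–C8 (made through a temporary O2–C10 tether); C10–C7; C3–C14; C11–C12.
Enabling feature: C3 is the quaternary carbon shared by the trione ring and the cyclopentane, and the trione ring is a masked phloroglucinol (O on C2, C4, C9; C1 and C5 unsubstituted) in which C3 lies para to O9, so a C9 phenoxide can be alkylated at C3 by a C14 tosylate.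
Forward ring order: arene, then cyclopentane (spiro, step 11), dihydrofuran tether (step 15), cycloheptene by Claisen ring expansion (step 16), last cyclohexane of the cage by radical closure (step 22); the C6–C7–C8 unit enters at C10 (step 14), geranyl at C5 (step 20), benzoyl at C1 (step 23).
Stereochemistry: C11 from an enantioselective Ireland–Claisen rearrangement (step 5); C3 because the C10 oxygen can reach only the enol ether carbon cis to it; C1 from suprafacial delivery in the Claisen step; C5 and C7 from the geometry of cage closure.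
Key step: step 11

Assumption: the (S,S)-diazaborolidine controller of step 5 is taken to give the (R)-acid 10 by analogy with its sense of induction on simple allyl esters; if the sense were reversed, the (R,R)-controller would be used with no other change.

**Route**

Step 1
Reactants: 1 4-hydroxy-2,6-dimethoxybenzaldehyde
Product: 2 4-(benzyloxy)-2,6-dimethoxybenzaldehyde
Conditions: BnBr, K2CO3, DMF, rt
Reagents that add atoms: benzyl bromide, BrCc1ccccc1
Why: Williamson ether synthesis at the only acidic hydroxyl masks the future C9 oxygen as a benzyl ether that is orthogonal to the methyl ethers and to the later silyl ether and tosylate.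

Step 2
Reactants: 2 4-(benzyloxy)-2,6-dimethoxybenzaldehyde; 3 p-toluenesulfonylmethyl isocyanide (TosMIC)
Product: 5 2-[4-(benzyloxy)-2,6-dimethoxyphenyl]acetonitrile, via oxazoline adduct 4 (not isolated)
Conditions: t-BuOK, DME, −40 °C; then MeOH, reflux
Reagents that add atoms: none
Why: Van Leusen reductive cyanation, in which the TosMIC anion adds to the aldehyde, closes to the 4-tosyl-2-oxazoline and on methanolysis loses methyl formate and sulfinate to leave the one-carbon-homologated nitrile whose new carbon is C10.

Step 3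
Reactants: 5 2-[4-(benzyloxy)-2,6-dimethoxyphenyl]acetonitrile
Product: 6 2-[4-(benzyloxy)-2,6-dimethoxyphenyl]acetic acid
Conditions: KOH, EtOH/H2O, reflux; then aq. HCl
Reagents that add atoms: water, O
Why: Alkaline nitrile hydrolysis of an unhindered arylacetonitrile, which the aryl benzyl and methyl ethers survive.

Step 4
Reactants: 6 2-[4-(benzyloxy)-2,6-dimethoxyphenyl]acetic acid; 7 prenol (3-methylbut-2-en-1-ol)
Product: 8 3-methylbut-2-en-1-yl 2-[4-(benzyloxy)-2,6-dimethoxyphenyl]acetate
Conditions: EDC·HCl, DMAP (cat.), CH2Cl2, 0 °C → rt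
Reagents that add atoms: none
Why: Steglich-type carbodiimide esterification joins the acid and the allylic alcohol under neutral conditions that leave the acid-sensitive prenyl unit intact.

Step 5
Reactants: 8 3-methylbut-2-en-1-yl 2-[4-(benzyloxy)-2,6-dimethoxyphenyl]acetate
Product: 10 (R)-2-[4-(benzyloxy)-2,6-dimethoxyphenyl]-3,3-dimethylpent-4-enoic acid, via boron ketene acetal 9 (not isolated)
Conditions: (S,S)-diazaborolidine bromide [from the (S,S)-bis-sulfonamide and BBr3], i-Pr2NEt, CH2Cl2, −78 → 4 °C; H2O work-up
Reagents that add atoms: none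
Why: Enantioselective Ireland–Claisen rearrangement in which the chiral boron ketene acetal passes through a chair [3,3] transition state with one enolate face shielded by the C2-symmetric sulfonamide ligand, forming C11–C12 and setting C11 as R, while C12 becomes a non-stereogenic gem-dimethyl quaternary carbon.

Step 6
Reactants: 10 (R)-2-[4-(benzyloxy)-2,6-dimethoxyphenyl]-3,3-dimethylpent-4-enoic acid
Product: 11 (R)-2-[4-(benzyloxy)-2,6-dimethoxyphenyl]-3,3-dimethylpent-4-en-1-ol
Conditions: LiAlH4, THF, 0 → 40 °C
Reagents that add atoms: none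
Why: Hydride reduction of the acid runs through the carboxylate, so the benzylic C11 centre is not enolised and the isolated alkene is untouched.

Step 7
Reactants: 11 (R)-2-[4-(benzyloxy)-2,6-dimethoxyphenyl]-3,3-dimethylpent-4-en-1-ol
Product: 12 (R)-tert-butyl{2-[4-(benzyloxy)-2,6-dimethoxyphenyl]-3,3-dimethylpent-4-enyloxy}dimethylsilane
Conditions: TBSCl, imidazole, DMF, rt
Reagents that add atoms: tert-butyldimethylsilyl chloride, CC(C)(C)[Si](C)(C)Cl
Why: Standard silylation protects the C10 hydroxyl so that it is neither tosylated in step 9 nor a competing nucleophile in step 11.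

Step 8
Reactants: 12 (R)-tert-butyl{2-[4-(benzyloxy)-2,6-dimethoxyphenyl]-3,3-dimethylpent-4-enyloxy}dimethylsilane
Product: 14 (R)-4-[4-(benzyloxy)-2,6-dimethoxyphenyl]-5-(tert-butyldimethylsilyloxy)-3,3-dimethylpentan-1-ol, via B-alkyl-9-BBN 13 (not isolated)
Conditions: 9-BBN, THF, rt → 50 °C; then NaOH, H2O2, 0 °C → rt
Reagents that add atoms: hydrogen peroxide, OO
Why: Hydroboration–oxidation of the monosubstituted alkene with a bulky dialkylborane places boron and then oxygen on the terminal carbon C14 (anti-Markovnikov) next to the quaternary C12.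

Step 9
Reactants: 14 (R)-4-[4-(benzyloxy)-2,6-dimethoxyphenyl]-5-(tert-butyldimethylsilyloxy)-3,3-dimethylpentan-1-ol
Product: 15 (R)-4-[4-(benzyloxy)-2,6-dimethoxyphenyl]-5-(tert-butyldimethylsilyloxy)-3,3-dimethylpentyl 4-methylbenzenesulfonate
Conditions: TsCl, Et3N, DMAP (cat.), CH2Cl2, 0 °C → rt
Reagents that add atoms: p-toluenesulfonyl chloride, Cc1ccc(cc1)S(Cl)(=O)=O
Why: Sulfonylation turns the primary C14 hydroxyl into the leaving group for the spirocyclisation.

Step 10
Reactants: 15 (R)-4-[4-(benzyloxy)-2,6-dimethoxyphenyl]-5-(tert-butyldimethylsilyloxy)-3,3-dimethylpentyl 4-methylbenzenesulfonate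
Product: 16 (R)-5-(tert-butyldimethylsilyloxy)-4-(4-hydroxy-2,6-dimethoxyphenyl)-3,3-dimethylpentyl 4-methylbenzenesulfonate
Conditions: H2 (1 atm), Pd/C, EtOAc, rt
Reagents that add atoms: none
Why: Catalytic hydrogenolysis cleaves the aryl benzyl ether under neutral conditions that spare the alkyl tosylate, the silyl ether and the methyl ethers, so the C9 phenol is freed without base and cannot cyclise prematurely.

Step 11
Reactants: 16 (R)-5-(tert-butyldimethylsilyloxy)-4-(4-hydroxy-2,6-dimethoxyphenyl)-3,3-dimethylpentyl 4-methylbenzenesulfonate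
Product: 18 (R)-1-[(tert-butyldimethylsilyloxy)methyl]-6,10-dimethoxy-2,2-dimethylspiro[4.5]deca-6,9-dien-8-one, via potassium phenoxide 17 (not isolated)
Conditions: t-BuOK (1.05 equiv), t-BuOH/THF, 0.01 M, rt → 50 °C
Reagents that add atoms: none
Why: The phenoxide 17 is an ambident nucleophile whose para carbon C3 displaces the tosylate at C14 in an intramolecular SN2 reaction, so aromaticity is traded for the cross-conjugated dienone 18, the bis(methyl enol ether) of a 2,2-disubstituted cyclohexane-1,3,5-trione. The closest known reaction type is Ar1-5 phenoxide participation, which turns 4-(4-hydroxyphenyl)butyl sulfonates into spiro[4.5]deca-6,9-dien-8-ones. The cyclopentane closes in the 5-exo-tet mode and the gem-dimethyl group at C12 favours the folded rotamer. No stereocentre is created, because C2 and C4 are identical arms and C3 stays non-stereogenic until step 15, while C11 is carried unchanged from step 5. The step needs C- over O-alkylation and ipso over ortho attack: the para tether cannot reach the oxygen, attack at C1 or C5 would need a seven-membered ring, and the two methoxy groups raise the electron density at C3. High dilution suppresses intermolecular O-alkylation, and the near-stoichiometric base leaves the silyl ether and the new enol ethers untouched.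

Step 12
Reactants: 18 (R)-1-[(tert-butyldimethylsilyloxy)methyl]-6,10-dimethoxy-2,2-dimethylspiro[4.5]deca-6,9-dien-8-one
Product: 19 (R)-1-(hydroxymethyl)-6,10-dimethoxy-2,2-dimethylspiro[4.5]deca-6,9-dien-8-one
Conditions: HF·pyridine, pyridine, THF, 0 °C → rt
Reagents that add atoms: none
Why: Buffered fluoride desilylation frees the C10 hydroxyl without forming an alkoxide, which would otherwise add to the neighbouring enol ether carbon.

Step 13
Reactants: 19 (R)-1-(hydroxymethyl)-6,10-dimethoxy-2,2-dimethylspiro[4.5]deca-6,9-dien-8-one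
Product: 20 (R)-6,10-dimethoxy-2,2-dimethyl-8-oxospiro[4.5]deca-6,9-diene-1-carbaldehyde
Conditions: Dess–Martin periodinane, NaHCO3, CH2Cl2, 0 °C
Reagents that add atoms: none
Why: Dess–Martin oxidation gives the hindered aldehyde under buffered, non-enolising conditions, so the C11 centre alpha to the new carbonyl is preserved.

Step 14
Reactants: 20 (R)-6,10-dimethoxy-2,2-dimethyl-8-oxospiro[4.5]deca-6,9-diene-1-carbaldehyde; 21 2-bromo-3-methylbut-2-ene
Product: 23 (1R)-1-(1-hydroxy-2,3-dimethylbut-2-enyl)-6,10-dimethoxy-2,2-dimethylspiro[4.5]deca-6,9-dien-8-one (C10 epimers), via alkenyllithium 22 (not isolated)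
Conditions: 21, t-BuLi (2 equiv), Et2O, −78 °C; then 20, THF, −78 °C; aq. NH4Cl at −78 °C
Reagents that add atoms: none
Why: Bromine–lithium exchange followed by 1,2-addition of the alkenyllithium to the aldehyde, which is far more electrophilic than the doubly vinylogous ester carbonyl, forms C10–C7 and brings in C6, C7 and C8 with its two methyl groups; the C10 epimer mixture is acceptable because step 15 is expected to be stereoconvergent.

Step 15
Reactants: 23 (1R)-1-(1-hydroxy-2,3-dimethylbut-2-enyl)-6,10-dimethoxy-2,2-dimethylspiro[4.5]deca-6,9-dien-8-one (C10 epimers)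
Product: 24 cyclic enol ether (O on C10 bonded to C2; C4 still OMe; alkenyl on C10 exo; C3 S, C10 R, C11 R)
Conditions: CSA (10 mol%), 5 Å molecular sieves, benzene, 60 °C
Reagents that add atoms: none
Why: Acid-catalysed transetherification of the vinylogous ester (addition–elimination at C2, 5-exo) by the C10 hydroxyl, which can reach only the enol ether carbon cis to it on the cyclopentane and so fixes C3; the allylic C10–O bond should ionise reversibly under the same acid, so both carbinol epimers are expected to drain into the less hindered exo-alkenyl isomer (alkenyl anti to the C12 methyl groups).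

Step 16
Reactants: 24 cyclic enol ether
Product: 25 bicyclo[4.3.1]decene vinylogous ester (C1–C8 bonded; C2 ketone; C10=C7 with methyl C6 on C7; C1 R, C3 S, C11 R)
Conditions: 1,2-dichlorobenzene, Na2CO3 (solid), 175 °C, sealed tube
Reagents that add atoms: none
Why: Claisen rearrangement of the 2-alkylidene-5-alkenyltetrahydrofuran unit (ring expansion to a cyclohept-4-enone) through a boat-like transition state, in which C8 is delivered suprafacially to the face of C1 that carries the tether and C11, so the C1–C8 bond and the C1 configuration are set together while the O–C10 bond is released as the C2 ketone and the C10=C7 alkene.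

Step 17
Reactants: 25 bicyclo[4.3.1]decene vinylogous ester
Product: 26 allylic alcohol (C6 hydroxymethyl on C7)
Conditions: SeO2 (0.3 equiv), t-BuOOH, CH2Cl2, rt
Reagents that add atoms: tert-butyl hydroperoxide, CC(C)(C)OO
Why: Selenium dioxide allylic oxidation (ene reaction then [2,3] shift) hydroxylates the methyl group on the more substituted alkene carbon C7, the only allylic C–H position at that end because C8 is quaternary, while C1–H cannot enolise towards C2 in the bridged ring and the dione is still masked as its methyl enol ether.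

Step 18
Reactants: 26 allylic alcohol
Product: 29 exocyclic alkene (C7=C6H2; C10 now CH2), via allyl sulfonylhydrazide 27 (not isolated), via allylic diazene 28 (not isolated)
Conditions: 2-nitrobenzenesulfonylhydrazide, PPh3, DEAD, THF, −30 °C → rt
Reagents that add atoms: none
Why: Reductive 1,3-transposition of a primary allylic alcohol, in which Mitsunobu displacement by the sulfonylhydrazide, loss of sulfinic acid to the monoalkyl diazene and retro-ene loss of N2 deliver hydrogen to C10 and move the double bond to the exocyclic C7=C6 position.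

Step 19
Reactants: 29 exocyclic alkene
Product: 30 1,3-dione (C4 and C9 ketones; C5 methylene; enolised)
Conditions: 1 M HCl, THF, rt
Reagents that add atoms: water, O
Why: Acid hydrolysis of the remaining vinylogous methyl ester unmasks the C4/C9 dione with its acidic C5 methylene under conditions too mild to protonate the 1,1-disubstituted alkene.

Step 20
Reactants: 30 1,3-dione; 31 geranyl acetate
Product: 32 C5-geranyl dione (C5 enolisable)
Conditions: Pd(PPh3)4 (5 mol%), DBU, THF, rt
Reagents that add atoms: none
Why: Tsuji–Trost allylation, in which the soft dione enolate attacks the unsubstituted terminus of the geranyl π-allyl complex of zerovalent palladium, any O-allyl product is re-ionised and funnelled to the C-allyl dione with the 2E geometry retained, and the hindered C1–H, which can enolise only towards C9, stays untouched.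

Step 21
Reactants: 32 C5-geranyl dione
Product: 33 C5-bromo C5-geranyl dione (C5 epimers)
Conditions: NBS, CH2Cl2, −78 → 0 °C
Reagents that add atoms: N-bromosuccinimide, BrN1C(=O)CCC1=O
Why: Electrophilic alpha-bromination of the enolised 2-alkyl-1,3-dione at C5 is much faster than attack on the unactivated alkenes and gives a tertiary bromide whose two C5 epimers converge in the next step.

Step 22
Reactants: 33 C5-bromo C5-geranyl dione
Product: 34 debenzoyl target (complete cage with geranyl on C5 and H on C1)
Conditions: Bu3SnH (syringe pump), AIBN (cat.), benzene, 80 °C, 0.005 M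
Reagents that add atoms: none
Why: Tin hydride radical cyclisation, in which the electrophilic 1,3-dicarbonyl radical at C5 adds in the 6-endo-trig mode to the terminal carbon C6 of the 1,1-disubstituted alkene held close to it by the bicyclic frame and the resulting tertiary C7 radical takes hydrogen from the stannane on its only open face, so C5 (geranyl outside) and C7 (hydrogen outside) are fixed by the geometry of the cage.

Step 23
Reactants: 34 debenzoyl target; 35 benzoyl chloride
Product: 37 CNP0168637.1, via bridgehead lithium enolate 36 (not isolated)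
Conditions: lithium 2,2,6,6-tetramethylpiperidide (from the amine and n-BuLi), THF, −78 °C; then 35, −78 → 0 °C
Reagents that add atoms: none
Why: Bridgehead deprotonation and C-acylation, in which C1–H is the only acidic proton left, the non-nucleophilic amide base spares the three hindered ketones and the bridgehead enolate cannot give a stable O-acyl product, so benzoylation occurs at carbon with retention.

**Compound list**
1 | 4-hydroxy-2,6-dimethoxybenzaldehyde | O=Cc1c(OC)cc(O)cc1OC | starting material
2 | 4-(benzyloxy)-2,6-dimethoxybenzaldehyde | O=Cc1c(OC)cc(OCc2ccccc2)cc1OC | intermediate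
3 | p-toluenesulfonylmethyl isocyanide (TosMIC) | Cc1ccc(cc1)S(=O)(=O)C[N+]#[C-] | starting material
4 | 5-[4-(benzyloxy)-2,6-dimethoxyphenyl]-4-tosyl-4,5-dihydrooxazole (racemic trans adduct, drawn without descriptors; not isolated) | Cc1ccc(cc1)S(=O)(=O)C1N=COC1c1c(OC)cc(OCc2ccccc2)cc1OC | intermediate
5 | 2-[4-(benzyloxy)-2,6-dimethoxyphenyl]acetonitrile | N#CCc1c(OC)cc(OCc2ccccc2)cc1OC | intermediate
6 | 2-[4-(benzyloxy)-2,6-dimethoxyphenyl]acetic acid | OC(=O)Cc1c(OC)cc(OCc2ccccc2)cc1OC | intermediate
7 | prenol (3-methylbut-2-en-1-ol) | CC(C)=CCO | starting material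
8 | 3-methylbut-2-en-1-yl 2-[4-(benzyloxy)-2,6-dimethoxyphenyl]acetate | CC(C)=CCOC(=O)Cc1c(OC)cc(OCc2ccccc2)cc1OC | intermediate
9 | boron ketene acetal of 8 on the (4S,5S)-diazaborolidine, aryl cis to O–B (not isolated) | CC(C)=CCO/C(=C/c1c(OC)cc(OCc2ccccc2)cc1OC)OB1N(S(=O)(=O)c2cc(cc(c2)C(F)(F)F)C(F)(F)F)[C@@H](c2ccccc2)[C@H](c2ccccc2)N1S(=O)(=O)c1cc(cc(c1)C(F)(F)F)C(F)(F)F | intermediate
10 | (R)-2-[4-(benzyloxy)-2,6-dimethoxyphenyl]-3,3-dimethylpent-4-enoic acid | OC(=O)[C@@H](c1c(OC)cc(OCc2ccccc2)cc1OC)C(C)(C)C=C | intermediate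
11 | (R)-2-[4-(benzyloxy)-2,6-dimethoxyphenyl]-3,3-dimethylpent-4-en-1-ol | OC[C@@H](c1c(OC)cc(OCc2ccccc2)cc1OC)C(C)(C)C=C | intermediate
12 | (R)-tert-butyl{2-[4-(benzyloxy)-2,6-dimethoxyphenyl]-3,3-dimethylpent-4-enyloxy}dimethylsilane | CC(C)(C)[Si](C)(C)OC[C@@H](c1c(OC)cc(OCc2ccccc2)cc1OC)C(C)(C)C=C | intermediate
13 | B-alkyl-9-borabicyclo[3.3.1]nonane from 12, boron on C14 (not isolated) | CC(C)(C)[Si](C)(C)OC[C@@H](c1c(OC)cc(OCc2ccccc2)cc1OC)C(C)(C)CCB1C2CCCC1CCC2 | intermediate
14 | (R)-4-[4-(benzyloxy)-2,6-dimethoxyphenyl]-5-(tert-butyldimethylsilyloxy)-3,3-dimethylpentan-1-ol | CC(C)(C)[Si](C)(C)OC[C@@H](c1c(OC)cc(OCc2ccccc2)cc1OC)C(C)(C)CCO | intermediate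
15 | (R)-4-[4-(benzyloxy)-2,6-dimethoxyphenyl]-5-(tert-butyldimethylsilyloxy)-3,3-dimethylpentyl 4-methylbenzenesulfonate | CC(C)(C)[Si](C)(C)OC[C@@H](c1c(OC)cc(OCc2ccccc2)cc1OC)C(C)(C)CCOS(=O)(=O)c1ccc(C)cc1 | intermediate
16 | (R)-5-(tert-butyldimethylsilyloxy)-4-(4-hydroxy-2,6-dimethoxyphenyl)-3,3-dimethylpentyl 4-methylbenzenesulfonate (key-step precursor) | CC(C)(C)[Si](C)(C)OC[C@@H](c1c(OC)cc(O)cc1OC)C(C)(C)CCOS(=O)(=O)c1ccc(C)cc1 | intermediate
17 | potassium phenoxide of 16 (not isolated) | [K+].CC(C)(C)[Si](C)(C)OC[C@@H](c1c(OC)cc([O-])cc1OC)C(C)(C)CCOS(=O)(=O)c1ccc(C)cc1 | intermediate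
18 | (R)-1-[(tert-butyldimethylsilyloxy)methyl]-6,10-dimethoxy-2,2-dimethylspiro[4.5]deca-6,9-dien-8-one (key-step product) | COC1=CC(=O)C=C(OC)C12CCC(C)(C)[C@H]2CO[Si](C)(C)C(C)(C)C | intermediate
19 | (R)-1-(hydroxymethyl)-6,10-dimethoxy-2,2-dimethylspiro[4.5]deca-6,9-dien-8-one | COC1=CC(=O)C=C(OC)C12CCC(C)(C)[C@H]2CO | intermediate
20 | (R)-6,10-dimethoxy-2,2-dimethyl-8-oxospiro[4.5]deca-6,9-diene-1-carbaldehyde | COC1=CC(=O)C=C(OC)C12CCC(C)(C)[C@H]2C=O | intermediate
21 | 2-bromo-3-methylbut-2-ene | CC(C)=C(C)Br | starting material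
22 | 3-methylbut-2-en-2-yllithium (not isolated) | [Li]C(C)=C(C)C | intermediate
23 | (1R)-1-(1-hydroxy-2,3-dimethylbut-2-enyl)-6,10-dimethoxy-2,2-dimethylspiro[4.5]deca-6,9-dien-8-one, both C10 epimers | COC1=CC(=O)C=C(OC)C12CCC(C)(C)[C@H]2C(O)C(C)=C(C)C | intermediate
24 | cyclic enol ether: dihydrofuran ring O–C2–C3–C11–C10 fused to the cyclopentane and to the 4-methoxydienone ring, 3-methylbut-2-en-2-yl on C10 exo (trans to C12); C3 S, C10 R, C11 R | COC1=CC(=O)C=C2O[C@@H](C(C)=C(C)C)[C@@H]3C(C)(C)CC[C@]123 | intermediate
25 | bicyclo[4.3.1]decene vinylogous ester: C1–C8 bond, C2 ketone, C10=C7 (methyl C6 on C7) in the ring C1–C2–C3–C11–C10–C7–C8, C4(OMe)=C5–C9=O; C1 R, C3 S, C11 R | COC1=CC(=O)[C@H]2C(C)(C)C(C)=C[C@@H]3C(C)(C)CC[C@@]13C2=O | intermediate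
26 | allylic alcohol: as 25 with CH2OH (C6) on C7 | COC1=CC(=O)[C@H]2C(C)(C)C(CO)=C[C@@H]3C(C)(C)CC[C@@]13C2=O | intermediate
27 | N-allyl-N-(2-nitrophenylsulfonyl)hydrazine at C6 (not isolated) | COC1=CC(=O)[C@H]2C(C)(C)C(CN(N)S(=O)(=O)c4ccccc4[N+](=O)[O-])=C[C@@H]3C(C)(C)CC[C@@]13C2=O | intermediate
28 | monoalkyl diazene at C6 (not isolated) | COC1=CC(=O)[C@H]2C(C)(C)C(CN=N)=C[C@@H]3C(C)(C)CC[C@@]13C2=O | intermediate
29 | exocyclic alkene: C7=C6H2, C10 methylene, C4(OMe)=C5–C9=O retained | COC1=CC(=O)[C@H]2C(C)(C)C(=C)C[C@@H]3C(C)(C)CC[C@@]13C2=O | intermediate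
30 | 1,3-dione: C4 and C9 ketones, C5 methylene (drawn as the keto form, enolised in solution), C2 ketone, C7=C6H2 | O=C1CC(=O)[C@H]2C(C)(C)C(=C)C[C@@H]3C(C)(C)CC[C@@]13C2=O | intermediate
31 | geranyl acetate | CC(=O)OC/C=C(\C)CCC=C(C)C | starting material
32 | C5-geranyl dione (C5 enolisable, drawn without descriptor) | O=C1C(C/C=C(\C)CCC=C(C)C)C(=O)[C@H]2C(C)(C)C(=C)C[C@@H]3C(C)(C)CC[C@@]13C2=O | intermediate
33 | C5-bromo C5-geranyl dione (both C5 epimers) | O=C1C(Br)(C/C=C(\C)CCC=C(C)C)C(=O)[C@H]2C(C)(C)C(=C)C[C@@H]3C(C)(C)CC[C@@]13C2=O | intermediate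
34 | debenzoyl target: full cage, geranyl on C5, hydrogen on C1 | CC(C)=CCC/C(C)=C/C[C@@]12C[C@H]3C[C@@H]4C(C)(C)CC[C@]4(C1=O)C(=O)[C@@H](C2=O)C3(C)C | intermediate
35 | benzoyl chloride | ClC(=O)c1ccccc1 | starting material
36 | bridgehead lithium enolate of 34, drawn as the C1-lithio form (not isolated) | CC(C)=CCC/C(C)=C/C[C@@]12C[C@H]3C[C@@H]4C(C)(C)CC[C@]4(C1=O)C(=O)[C@@]([Li])(C2=O)C3(C)C | intermediate
37 | CNP0168637.1 | CC(C)=CCC/C(C)=C/C[C@@]12C[C@H]3C[C@@H]4C(C)(C)CC[C@]4(C1=O)C(=O)[C@@](C(=O)c1ccccc1)(C2=O)C3(C)C | target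

**Step count and weak points**
Total step count: 23. Longest linear sequence: 23 steps (1 to 37); compounds 3, 7, 21, 31 and 35 are bought, so there is no separate fragment synthesis.

Steps most likely to fail:

Step 16 (Claisen ring expansion). The allylic C10–O bond may break heterolytically, because the vinylogous ester oxygen is a good leaving group, so that a formal 1,3-shift to C10 or elimination to a diene outruns the concerted rearrangement. The fallback sets out from 24 and comes back to the route at 25. It lowers the oxidation level at C9 so that the migrating oxygen belongs to an ordinary dienyl ether. 1,2-Reduction of 24 with i-Bu2AlH (CH2Cl2, −78 °C) should give the dienol F1. Silylation (TBSCl, imidazole, DMF) should give the silyl ether F2, which is heated (toluene, 150 °C, solid Na2CO3) to undergo the same ring expansion to the rearranged silyl ether F3. HF·pyridine then frees the hydroxy ketone F4, and Dess–Martin oxidation of its allylic alcohol restores the vinylogous ester 25.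

Step 15 (stereoconvergent ring closure). The allylic alcohol may dehydrate under acid, or the C10 epimers may fail to equilibrate, leaving material as the endo isomer that cannot rearrange. The fallback sets out from 23 and comes back at 24. The C10 epimers of 23 are separated by chromatography. The (10R) epimer is closed under basic, non-ionising conditions (NaH, THF, 0 °C), where the alkoxide adds to C2 and expels methoxide with retention at C10 to give 24. The (10S) epimer is oxidised with Dess–Martin periodinane to the enone F5 and reduced again under Luche conditions (NaBH4, CeCl3·7H2O, MeOH) to the epimer mixture 23 for another cycle.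

Step 22 (radical cage closure). The stabilised C5 radical may be reduced by the stannane before it cyclises, or it may attack the internal alkene carbon C7 in the 5-exo mode. The fallback is polar; it sets out from 29 and comes back at 34.
- Hydroboration–oxidation of the exocyclic alkene of 29 from its outer face (9-BBN, THF; then NaOH, H2O2) should give the primary alcohol F6 with C6 turned inward towards C5.
- An Appel reaction (I2, PPh3, imidazole, CH2Cl2) converts it to the iodide F7.
- Hydrolysis of the vinylogous ester (1 M HCl, THF) gives the dione iodide F8.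
- K2CO3 in DMF closes the cage by intramolecular C-alkylation of the dione at C5, giving the cage dione without geranyl F9.
- LiN(i-Pr)2 (THF, −78 °C) should deprotonate the less hindered bridgehead C5 (next to CH2 rather than CMe2), and geranyl bromide then gives 34.

Further compounds
F1 | step 16 | dienol: 24 with C9 carbonyl reduced to CH–OH (C9 epimers) | COC1=CC(O)C=C2O[C@@H](C(C)=C(C)C)[C@@H]3C(C)(C)CC[C@]123
F2 | step 16 | tert-butyldimethylsilyl ether of F1 | COC1=CC(O[Si](C)(C)C(C)(C)C)C=C2O[C@@H](C(C)=C(C)C)[C@@H]3C(C)(C)CC[C@]123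
F3 | step 16 | rearranged silyl ether: skeleton of 25 with C9 as CH–OTBS | COC1=CC(O[Si](C)(C)C(C)(C)C)[C@H]2C(C)(C)C(C)=C[C@@H]3C(C)(C)CC[C@@]13C2=O
F4 | step 16 | hydroxy ketone: skeleton of 25 with C9 as CH–OH | COC1=CC(O)[C@H]2C(C)(C)C(C)=C[C@@H]3C(C)(C)CC[C@@]13C2=O
F5 | step 15 | enone: 23 with C10 oxidised to the ketone | COC1=CC(=O)C=C(OC)C12CCC(C)(C)[C@H]2C(=O)C(C)=C(C)C
F6 | step 22 | primary alcohol: 29 with C7–H and CH2OH (C6) on C7 directed towards C5 | COC1=CC(=O)[C@H]2C(C)(C)[C@@H](CO)C[C@@H]3C(C)(C)CC[C@@]13C2=O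
F7 | step 22 | iodide from F6 | COC1=CC(=O)[C@H]2C(C)(C)[C@@H](CI)C[C@@H]3C(C)(C)CC[C@@]13C2=O
F8 | step 22 | dione iodide: F7 with the C4/C9 dione unmasked | O=C1CC(=O)[C@H]2C(C)(C)[C@@H](CI)C[C@@H]3C(C)(C)CC[C@@]13C2=O
F9 | step 22 | cage dione without geranyl: hydrogen on C1 and on C5 | [C@@H]12C[C@H]3C[C@@H]4C(C)(C)CC[C@]4(C1=O)C(=O)[C@@H](C2=O)C3(C)C
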